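**Retrosynthetic overview**

1. Feature: in ring A the ring oxygen O1 (on C7a) and the methoxy oxygen (on C7) sit on neighbouring carbons. These two carbons are the ends of a C7–C7a aryne, so both C–O bonds can come from one fluoroarene whose C3a side chain already holds the C2 oxygen.
2. Late disconnections: the C3–CH2O–acyl ester (Steglich coupling with O-silyl p-coumaric acid) and C7–OMe (from C7–Bpin by oxidation and methylation).
3. Key disconnection: O1–C7a and C7–B across the aryne. The furan ring (O1, C2, C3, C3a, C7a) is the only ring formed, and it is closed onto the preformed ring A with C2 and C3 already set.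
4. C2–C3 bond and both stereocentres: Evans syn-aldol of the (R)-4-benzyloxazolidinone imide of the fluoroarylacetic acid with O-TIPS vanillin, then reductive auxiliary removal and primary silylation.
5. C5 side chain: B-alkyl Suzuki–Miyaura coupling of an allyl silyl ether/9-BBN adduct with 5-bromo-2-fluorophenylacetic acid.

Key step: step 8

Remark: ring A positions use benzofuran numbering (O1, C2, C3, C3a, C4–C7, C7a) and guaiacyl ring positions are primed; the auxiliary and the silyl chlorides are taken as commercial.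
Remark: the chain hydroxyl is carried as a TBDPS ether and the C3 hydroxymethyl as a TBS ether, so that step 11 can tell the two primary silyl ethers apart by acid lability.

**Route**

Step 1
Reactants: 1 allyl alcohol
Product: 2 allyl tert-butyldiphenylsilyl ether
Conditions: TBDPSCl, imidazole, CH2Cl2, 0 °C → rt
Reagents that add atoms: tert-butyl(chloro)diphenylsilane, CC(C)(C)[Si](Cl)(c1ccccc1)c1ccccc1
Why: Imidazole-promoted silylation of a primary alcohol is routine, and the TBDPS ether should survive the later acid-mediated TBS cleavage.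

Step 2
Reactants: 2 allyl tert-butyldiphenylsilyl ether; 3 5-bromo-2-fluorophenylacetic acid
Product: 5 2-{5-[3-(tert-butyldiphenylsilyloxy)propyl]-2-fluorophenyl}acetic acid, via alkylborane 4 (not isolated)
Conditions: 2 (1.3 equiv), 9-BBN (0.5 M in THF), 0 °C → rt; then 3, PdCl2(dppf)·CH2Cl2 (5 mol %), aq. K3PO4 (4 equiv), DMF/THF, 60 °C; citric acid work-up
Reagents that add atoms: none
Why: Anti-Markovnikov hydroboration puts boron on the terminal carbon, and the B-alkyl-9-BBN then couples with the aryl bromide in a B-alkyl Suzuki–Miyaura reaction, with the acid carried as its potassium carboxylate and the C–F bond left untouched.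

Step 3
Reactants: 5 2-{5-[3-(tert-butyldiphenylsilyloxy)propyl]-2-fluorophenyl}acetic acid; 6 (R)-4-benzyloxazolidin-2-one
Product: 8 (R)-4-benzyl-3-(2-{5-[3-(tert-butyldiphenylsilyloxy)propyl]-2-fluorophenyl}acetyl)oxazolidin-2-one, via mixed pivalic anhydride 7 (not isolated)
Conditions: PivCl, Et3N, THF, −20 → 0 °C; then 6, LiCl, 0 °C → rt
Reagents that add atoms: none
Why: N-Acylation of the oxazolidinone through the mixed pivalic anhydride under LiCl/Et3N is the mild standard imide synthesis and avoids the ketene formation to which arylacetyl chlorides are prone.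

Step 4
Reactants: 9 vanillin
Product: 10 3-methoxy-4-(triisopropylsilyloxy)benzaldehyde
Conditions: TIPSCl, imidazole, DMF, rt
Reagents that add atoms: chlorotriisopropylsilane, CC(C)[Si](Cl)(C(C)C)C(C)C
Why: Phenol silylation removes the acidic O–H, and the bulky TIPS ether should tolerate the boron aldol, LiBH4 and s-BuLi.

Step 5
Reactants: 8 (R)-4-benzyl-3-(2-{5-[3-(tert-butyldiphenylsilyloxy)propyl]-2-fluorophenyl}acetyl)oxazolidin-2-one; 10 3-methoxy-4-(triisopropylsilyloxy)benzaldehyde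
Product: 13 (R)-4-benzyl-3-[(2R,3R)-2-{5-[3-(tert-butyldiphenylsilyloxy)propyl]-2-fluorophenyl}-3-hydroxy-3-(3-methoxy-4-triisopropylsilyloxyphenyl)propanoyl]oxazolidin-2-one, via dibutylboron Z-enolate 11 (not isolated), via dibutylboron aldolate 12 (not isolated)
Conditions: Bu2BOTf (1.2 equiv), iPr2NEt (1.4 equiv), CH2Cl2, −78 → 0 °C; 10, −78 → 0 °C; pH 7 buffer, MeOH, 30 % H2O2, 0 °C
Reagents that add atoms: none
Why: Evans syn-aldol: the Z boron enolate reacts through a closed Zimmerman–Traxler chair with the auxiliary carbonyl turned away from the enolate oxygen, so the aldehyde adds to the face opposite the benzyl group and the (R)-auxiliary sets both new stereocentres (2R,3R; the future C3 and C2) in the syn relationship.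

Step 6
Reactants: 13 syn-aldol adduct
Product: 14 (1R,2S)-2-{5-[3-(tert-butyldiphenylsilyloxy)propyl]-2-fluorophenyl}-1-(3-methoxy-4-triisopropylsilyloxyphenyl)propane-1,3-diol
Conditions: LiBH4, MeOH (1.1 equiv), THF, 0 °C
Reagents that add atoms: none
Why: Reductive cleavage of the N-acyl oxazolidinone with LiBH4 attacks the exocyclic carbonyl and should release the primary alcohol without touching either stereocentre, the low temperature limiting retro-aldol.

Step 7
Reactants: 14 (1R,2S)-diol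
Product: 15 (1R,2S)-3-(tert-butyldimethylsilyloxy)-2-{5-[3-(tert-butyldiphenylsilyloxy)propyl]-2-fluorophenyl}-1-(3-methoxy-4-triisopropylsilyloxyphenyl)propan-1-ol
Conditions: TBSCl (1.05 equiv), imidazole, CH2Cl2, 0 °C
Reagents that add atoms: tert-butyl(chloro)dimethylsilane, CC(C)(C)[Si](C)(C)Cl
Why: Silylation should take place at the primary hydroxyl only, the secondary benzylic hydroxyl being much more hindered.

Step 8
Reactants: 15 (1R,2S)-3-(tert-butyldimethylsilyloxy)-2-{5-[3-(tert-butyldiphenylsilyloxy)propyl]-2-fluorophenyl}-1-(3-methoxy-4-triisopropylsilyloxyphenyl)propan-1-ol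
Product: 19 (2R,3S)-3-[(tert-butyldimethylsilyloxy)methyl]-5-[3-(tert-butyldiphenylsilyloxy)propyl]-2-(3-methoxy-4-triisopropylsilyloxyphenyl)-7-(4,4,5,5-tetramethyl-1,3,2-dioxaborolan-2-yl)-2,3-dihydrobenzofuran, via C7-lithiated fluoroarene alkoxide 16 (not isolated), via aryne alkoxide 17 (not isolated), via C7-lithio dihydrobenzofuran 18 (not isolated)
Conditions: s-BuLi (2.1 equiv), THF (0.02 M), −78 °C, 1.5 h; −78 → −30 °C; recool to −78 °C, iPrOBpin (3 equiv), → rt; aq. NH4Cl
Reagents that add atoms: 2-isopropoxy-4,4,5,5-tetramethyl-1,3,2-dioxaborolane, CC(C)OB1OC(C)(C)C(C)(C)O1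
Why: One equivalent of s-BuLi forms the C2 lithium alkoxide and the second removes C7–H, the only hydrogen next to fluorine, to give 16; on warming 16 expels LiF to the C7–C7a aryne 17, the tethered alkoxide adds to C7a, and the resulting C7 aryllithium 18, now ortho to the new ether oxygen, is quenched by iPrOBpin. The closest known reaction type is the intramolecular addition of a tethered alkoxide to an aryne generated from a haloarene with strong base, followed by electrophilic capture of the ortho-metalated aryl ether. The furan ring (O1, C2, C3, C3a, C7a) is closed by O1–C7a bond formation in a 5-exo-dig mode with respect to the aryne bond. No stereocentre is formed: the C2–O and C3–C bonds stay intact, so the syn (1R,2S) arrangement of 15 is carried unchanged into the trans (2R,3S) ring. The step needs lithiation at C7 only and oxygen delivery to C7a only; the first is secured by the acidifying fluorine with its single ortho hydrogen and by omitting TMEDA so that methoxy- or alkoxide-directed lithiation of the guaiacyl ring stays slow at −78 °C, the second by the tether, which can reach C7a but not C7. An alkyllithium rather than a lithium amide is used so that no N–H is present to protonate 18, and two equivalents at high dilution limit addition of s-BuLi or of a second aryllithium to the aryne.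

Step 9
Reactants: 19 C7 pinacol boronate
Product: 20 (2R,3S)-3-[(tert-butyldimethylsilyloxy)methyl]-5-[3-(tert-butyldiphenylsilyloxy)propyl]-2-(3-methoxy-4-triisopropylsilyloxyphenyl)-2,3-dihydrobenzofuran-7-ol
Conditions: NaBO3·4H2O, THF/H2O (1:1), rt
Reagents that add atoms: sodium perborate, [Na+].[Na+].O[B-]1(O)OO[B-](O)(O)OO1
Why: Perborate oxidation of the aryl boronate (1,2-shift of the aryl group from boron to peroxide oxygen) gives the C7 phenol at the same ring position under mildly basic conditions that the aryl TIPS ether should tolerate.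

Step 10
Reactants: 20 C7 phenol
Product: 21 (2R,3S)-3-[(tert-butyldimethylsilyloxy)methyl]-5-[3-(tert-butyldiphenylsilyloxy)propyl]-7-methoxy-2-(3-methoxy-4-triisopropylsilyloxyphenyl)-2,3-dihydrobenzofuran
Conditions: MeI, K2CO3, acetone, 40 °C
Reagents that add atoms: iodomethane, CI
Why: Williamson O-methylation of the only free phenol; all other oxygens are silylated or etherified.

Step 11
Reactants: 21 C7 methyl ether
Product: 22 {(2R,3S)-5-[3-(tert-butyldiphenylsilyloxy)propyl]-7-methoxy-2-(3-methoxy-4-triisopropylsilyloxyphenyl)-2,3-dihydrobenzofuran-3-yl}methanol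
Conditions: CSA (0.1 equiv), MeOH/CH2Cl2 (1:1), 0 °C
Reagents that add atoms: none
Why: Acid-catalysed methanolysis cleaves a primary TBS ether far faster than a TBDPS ether, and aryl TIPS ethers are acid-stable, so only the C3 hydroxymethyl should be released.

Step 12
Reactants: 23 p-coumaric acid
Product: 25 (E)-3-[4-(triisopropylsilyloxy)phenyl]prop-2-enoic acid, via bis-silylated coumarate 24 (not isolated)
Conditions: TIPSCl (2.3 equiv), imidazole, DMF, rt; then K2CO3, MeOH/THF/H2O, 0 °C; citric acid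
Reagents that add atoms: chlorotriisopropylsilane, CC(C)[Si](Cl)(C(C)C)C(C)C
Why: Exhaustive silylation followed by mild carbonate hydrolysis of the labile silyl ester should leave the aryl TIPS ether and the E alkene intact.

Step 13
Reactants: 22 C3 hydroxymethyl compound; 25 (E)-3-[4-(triisopropylsilyloxy)phenyl]prop-2-enoic acid
Product: 26 {(2R,3S)-5-[3-(tert-butyldiphenylsilyloxy)propyl]-7-methoxy-2-(3-methoxy-4-triisopropylsilyloxyphenyl)-2,3-dihydrobenzofuran-3-yl}methyl (E)-3-[4-(triisopropylsilyloxy)phenyl]prop-2-enoate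
Conditions: EDC·HCl, DMAP, CH2Cl2, 0 °C → rt
Reagents that add atoms: none
Why: Steglich esterification (carbodiimide activation, DMAP acyl transfer) acylates the only free hydroxyl and does not affect C2 or C3.

Step 14
Reactants: 26 fully silylated ester
Product: 27 [(2R,3S)-2-(4-hydroxy-3-methoxyphenyl)-5-(3-hydroxypropyl)-7-methoxy-2,3-dihydrobenzofuran-3-yl]methyl (E)-3-(4-hydroxyphenyl)prop-2-enoate (CNP0202924.1)
Conditions: TBAF/AcOH (1:1, 4 equiv), THF, 0 °C → rt
Reagents that add atoms: none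
Why: Fluoride-mediated desilylation removes the two aryl TIPS groups and the primary TBDPS group, and the acetic acid buffer should suppress hydrolysis or transesterification of the cinnamate ester.

**Compound list**

1 | allyl alcohol | C=CCO | starting material
2 | allyl tert-butyldiphenylsilyl ether | C=CCO[Si](c1ccccc1)(c1ccccc1)C(C)(C)C | intermediate
3 | 5-bromo-2-fluorophenylacetic acid | OC(=O)Cc1cc(Br)ccc1F | starting material
4 | 9-[3-(tert-butyldiphenylsilyloxy)propyl]-9-borabicyclo[3.3.1]nonane (formed in the flask) | CC(C)(C)[Si](OCCCB1C2CCCC1CCC2)(c1ccccc1)c1ccccc1 | intermediate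
5 | 2-{5-[3-(tert-butyldiphenylsilyloxy)propyl]-2-fluorophenyl}acetic acid | OC(=O)Cc1cc(CCCO[Si](c2ccccc2)(c2ccccc2)C(C)(C)C)ccc1F | intermediate
6 | (R)-4-benzyloxazolidin-2-one | O=C1N[C@H](Cc2ccccc2)CO1 | starting material
7 | mixed pivalic anhydride of 5 (formed in the flask) | CC(C)(C)C(=O)OC(=O)Cc1cc(CCCO[Si](c2ccccc2)(c2ccccc2)C(C)(C)C)ccc1F | intermediate
8 | (R)-4-benzyl-3-(2-{5-[3-(tert-butyldiphenylsilyloxy)propyl]-2-fluorophenyl}acetyl)oxazolidin-2-one | O=C(Cc1cc(CCCO[Si](c2ccccc2)(c2ccccc2)C(C)(C)C)ccc1F)N1[C@H](Cc2ccccc2)COC1=O | intermediate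
9 | vanillin | COc1cc(C=O)ccc1O | starting material
10 | 3-methoxy-4-(triisopropylsilyloxy)benzaldehyde | COc1cc(C=O)ccc1O[Si](C(C)C)(C(C)C)C(C)C | intermediate
11 | dibutylboron Z-enolate of 8 (formed in the flask) | CCCCB(CCCC)O/C(=C\c1cc(CCCO[Si](c2ccccc2)(c2ccccc2)C(C)(C)C)ccc1F)N1[C@H](Cc2ccccc2)COC1=O | intermediate
12 | dibutylboron aldolate of 13 (formed in the flask) | COc1cc([C@H](OB(CCCC)CCCC)[C@H](C(=O)N2[C@H](Cc3ccccc3)COC2=O)c2cc(CCCO[Si](c3ccccc3)(c3ccccc3)C(C)(C)C)ccc2F)ccc1O[Si](C(C)C)(C(C)C)C(C)C | intermediate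
13 | (R)-4-benzyl-3-[(2R,3R)-2-{5-[3-(tert-butyldiphenylsilyloxy)propyl]-2-fluorophenyl}-3-hydroxy-3-(3-methoxy-4-triisopropylsilyloxyphenyl)propanoyl]oxazolidin-2-one (syn) | COc1cc([C@H](O)[C@H](C(=O)N2[C@H](Cc3ccccc3)COC2=O)c2cc(CCCO[Si](c3ccccc3)(c3ccccc3)C(C)(C)C)ccc2F)ccc1O[Si](C(C)C)(C(C)C)C(C)C | intermediate
14 | (1R,2S)-2-{5-[3-(tert-butyldiphenylsilyloxy)propyl]-2-fluorophenyl}-1-(3-methoxy-4-triisopropylsilyloxyphenyl)propane-1,3-diol | COc1cc([C@H](O)[C@H](CO)c2cc(CCCO[Si](c3ccccc3)(c3ccccc3)C(C)(C)C)ccc2F)ccc1O[Si](C(C)C)(C(C)C)C(C)C | intermediate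
15 | (1R,2S)-3-(tert-butyldimethylsilyloxy)-2-{5-[3-(tert-butyldiphenylsilyloxy)propyl]-2-fluorophenyl}-1-(3-methoxy-4-triisopropylsilyloxyphenyl)propan-1-ol (syn; key-step precursor) | COc1cc([C@H](O)[C@H](CO[Si](C)(C)C(C)(C)C)c2cc(CCCO[Si](c3ccccc3)(c3ccccc3)C(C)(C)C)ccc2F)ccc1O[Si](C(C)C)(C(C)C)C(C)C | intermediate
16 | C2 lithium alkoxide of 15 lithiated at C7 (formed in the flask) | COc1cc([C@H](O[Li])[C@H](CO[Si](C)(C)C(C)(C)C)c2cc(CCCO[Si](c3ccccc3)(c3ccccc3)C(C)(C)C)cc([Li])c2F)ccc1O[Si](C(C)C)(C(C)C)C(C)C | intermediate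
17 | C7–C7a aryne bearing the C2 lithium alkoxide (formed in the flask) | COc1cc([C@H](O[Li])[C@H](CO[Si](C)(C)C(C)(C)C)C2=CC(CCCO[Si](c3ccccc3)(c3ccccc3)C(C)(C)C)=CC#C2)ccc1O[Si](C(C)C)(C(C)C)C(C)C | intermediate
18 | (2R,3S)-7-lithio-2,3-dihydrobenzofuran corresponding to 19 (formed in the flask) | COc1cc([C@@H]2Oc3c([Li])cc(CCCO[Si](c4ccccc4)(c4ccccc4)C(C)(C)C)cc3[C@H]2CO[Si](C)(C)C(C)(C)C)ccc1O[Si](C(C)C)(C(C)C)C(C)C | intermediate
19 | (2R,3S)-3-[(tert-butyldimethylsilyloxy)methyl]-5-[3-(tert-butyldiphenylsilyloxy)propyl]-2-(3-methoxy-4-triisopropylsilyloxyphenyl)-7-(4,4,5,5-tetramethyl-1,3,2-dioxaborolan-2-yl)-2,3-dihydrobenzofuran (trans; key-step product) | COc1cc([C@@H]2Oc3c(B4OC(C)(C)C(C)(C)O4)cc(CCCO[Si](c4ccccc4)(c4ccccc4)C(C)(C)C)cc3[C@H]2CO[Si](C)(C)C(C)(C)C)ccc1O[Si](C(C)C)(C(C)C)C(C)C | intermediate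
20 | (2R,3S)-3-[(tert-butyldimethylsilyloxy)methyl]-5-[3-(tert-butyldiphenylsilyloxy)propyl]-2-(3-methoxy-4-triisopropylsilyloxyphenyl)-2,3-dihydrobenzofuran-7-ol | COc1cc([C@@H]2Oc3c(O)cc(CCCO[Si](c4ccccc4)(c4ccccc4)C(C)(C)C)cc3[C@H]2CO[Si](C)(C)C(C)(C)C)ccc1O[Si](C(C)C)(C(C)C)C(C)C | intermediate
21 | (2R,3S)-3-[(tert-butyldimethylsilyloxy)methyl]-5-[3-(tert-butyldiphenylsilyloxy)propyl]-7-methoxy-2-(3-methoxy-4-triisopropylsilyloxyphenyl)-2,3-dihydrobenzofuran | COc1cc([C@@H]2Oc3c(OC)cc(CCCO[Si](c4ccccc4)(c4ccccc4)C(C)(C)C)cc3[C@H]2CO[Si](C)(C)C(C)(C)C)ccc1O[Si](C(C)C)(C(C)C)C(C)C | intermediate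
22 | {(2R,3S)-5-[3-(tert-butyldiphenylsilyloxy)propyl]-7-methoxy-2-(3-methoxy-4-triisopropylsilyloxyphenyl)-2,3-dihydrobenzofuran-3-yl}methanol | COc1cc([C@@H]2Oc3c(OC)cc(CCCO[Si](c4ccccc4)(c4ccccc4)C(C)(C)C)cc3[C@H]2CO)ccc1O[Si](C(C)C)(C(C)C)C(C)C | intermediate
23 | p-coumaric acid | OC(=O)/C=C/c1ccc(O)cc1 | starting material
24 | triisopropylsilyl (E)-3-[4-(triisopropylsilyloxy)phenyl]prop-2-enoate (formed in the flask) | CC(C)[Si](OC(=O)/C=C/c1ccc(O[Si](C(C)C)(C(C)C)C(C)C)cc1)(C(C)C)C(C)C | intermediate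
25 | (E)-3-[4-(triisopropylsilyloxy)phenyl]prop-2-enoic acid | OC(=O)/C=C/c1ccc(O[Si](C(C)C)(C(C)C)C(C)C)cc1 | intermediate
26 | {(2R,3S)-5-[3-(tert-butyldiphenylsilyloxy)propyl]-7-methoxy-2-(3-methoxy-4-triisopropylsilyloxyphenyl)-2,3-dihydrobenzofuran-3-yl}methyl (E)-3-[4-(triisopropylsilyloxy)phenyl]prop-2-enoate | COc1cc([C@@H]2Oc3c(OC)cc(CCCO[Si](c4ccccc4)(c4ccccc4)C(C)(C)C)cc3[C@H]2COC(=O)/C=C/c2ccc(O[Si](C(C)C)(C(C)C)C(C)C)cc2)ccc1O[Si](C(C)C)(C(C)C)C(C)C | intermediate
27 | [(2R,3S)-2-(4-hydroxy-3-methoxyphenyl)-5-(3-hydroxypropyl)-7-methoxy-2,3-dihydrobenzofuran-3-yl]methyl (E)-3-(4-hydroxyphenyl)prop-2-enoate (CNP0202924.1) | COc1cc([C@@H]2Oc3c(OC)cc(CCCO)cc3[C@H]2COC(=O)/C=C/c2ccc(O)cc2)ccc1O | target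

Total step count: 14.
Longest linear sequence: 12 steps (1 → 2 → 5 → 8 → 13 → 14 → 15 → 19 → 20 → 21 → 22 → 26 → 27; steps 4 and 12 make the side fragments).

**Steps most likely to fail**

1. Step 8 (key step).
 - What may go wrong: lithiation on the guaiacyl ring (C2′–H, between the methoxy group and the benzylic alkoxide) instead of at C7; consumption of the aryne by s-BuLi or by a second aryllithium; silyl migration to the C2 alkoxide; or protonation of the C7 carbanion before borylation.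
 - Fallback (sets out from aldehyde 10, with borane 4 and auxiliary 6; returns at 21): both ring A oxygens are brought in from the start and the furan ring is closed through the C2–O1 bond instead. Commercial 5-bromo-2-hydroxy-3-methoxybenzaldehyde is benzylated (BnBr, K2CO3, DMF) to 2-(benzyloxy)-5-bromo-3-methoxybenzaldehyde F1. Van Leusen reductive cyanation (TosMIC, t-BuOK, DME, then MeOH, reflux) converts it into arylacetonitrile F2, and hydrolysis (KOH, aq. EtOH, reflux) gives arylacetic acid F3. Coupling with 4 under the conditions of step 2 should give chain-bearing acid F4, and acylation of 6 as in step 3 gives imide F5. The boron aldol with 10 as in step 5 gives syn adduct F6, LiBH4 gives diol F7, and TBSCl gives primary silyl ether F8. Hydrogenolysis (H2, Pd/C, EtOAc) releases ring A phenol F9. Brief treatment with CSA in CH2Cl2 at 0 °C should ionise the p-silyloxybenzylic alcohol, and the phenol should close the ring trans to the C3 substituent, whose configuration comes from the auxiliary. This gives 21 with the C7 methoxy group already present, so steps 8–10 are not needed.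

2. Step 5.
 - What may go wrong: erosion of syn selectivity at the carbinol carbon through reversible aldolisation (the α-aryl enolate is stabilised and the aldehyde is electron-rich), or retro-aldol on work-up.
 - Fallback (sets out from 15, obtained as a mixture of carbinol epimers after steps 6 and 7; returns at 15): the mixture is oxidised with Dess–Martin periodinane (NaHCO3, CH2Cl2, 0 °C) to the single α-aryl ketone F10. Reduction with LiBH(s-Bu)3 (THF, −78 °C) should deliver hydride anti to the C2 aryl group (Felkin–Anh control) and so return syn 15. Both operations are kept cold and free of base, because the α-aryl ketone stereocentre can epimerise.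

3. Step 2.
 - What may go wrong: slow transmetalation or protodeboronation of the alkylborane in the presence of the carboxylate, so that the coupling stalls.
 - Fallback (sets out from 3; returns at 5): the chain is attached by sp–sp2 coupling and reduction on a neutral ester. Fischer esterification of 3 (MeOH, H2SO4) gives methyl 2-(5-bromo-2-fluorophenyl)acetate F11. Sonogashira coupling with propargyl alcohol (PdCl2(PPh3)2, CuI, Et3N, 70 °C) gives arylalkynol F12, and hydrogenation (H2, Pd/C, EtOAc) gives 3-hydroxypropyl ester F13. Silylation (TBDPSCl, imidazole) gives silyl ether ester F14, and saponification (LiOH, THF/H2O, rt) gives 5.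

**Further compounds**

F1 | step 8 | 2-(benzyloxy)-5-bromo-3-methoxybenzaldehyde | COc1cc(Br)cc(C=O)c1OCc1ccccc1
F2 | step 8 | 2-[2-(benzyloxy)-5-bromo-3-methoxyphenyl]acetonitrile | COc1cc(Br)cc(CC#N)c1OCc1ccccc1
F3 | step 8 | 2-[2-(benzyloxy)-5-bromo-3-methoxyphenyl]acetic acid | COc1cc(Br)cc(CC(=O)O)c1OCc1ccccc1
F4 | step 8 | 2-{2-(benzyloxy)-5-[3-(tert-butyldiphenylsilyloxy)propyl]-3-methoxyphenyl}acetic acid | COc1cc(CCCO[Si](c2ccccc2)(c2ccccc2)C(C)(C)C)cc(CC(=O)O)c1OCc1ccccc1
F5 | step 8 | (R)-4-benzyl-3-(2-{2-(benzyloxy)-5-[3-(tert-butyldiphenylsilyloxy)propyl]-3-methoxyphenyl}acetyl)oxazolidin-2-one | COc1cc(CCCO[Si](c2ccccc2)(c2ccccc2)C(C)(C)C)cc(CC(=O)N2[C@H](Cc3ccccc3)COC2=O)c1OCc1ccccc1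
F6 | step 8 | (R)-4-benzyl-3-[(2R,3R)-2-{2-(benzyloxy)-5-[3-(tert-butyldiphenylsilyloxy)propyl]-3-methoxyphenyl}-3-hydroxy-3-(3-methoxy-4-triisopropylsilyloxyphenyl)propanoyl]oxazolidin-2-one | COc1cc([C@H](O)[C@H](C(=O)N2[C@H](Cc3ccccc3)COC2=O)c2cc(CCCO[Si](c3ccccc3)(c3ccccc3)C(C)(C)C)cc(OC)c2OCc2ccccc2)ccc1O[Si](C(C)C)(C(C)C)C(C)C
F7 | step 8 | (1R,2S)-2-{2-(benzyloxy)-5-[3-(tert-butyldiphenylsilyloxy)propyl]-3-methoxyphenyl}-1-(3-methoxy-4-triisopropylsilyloxyphenyl)propane-1,3-diol | COc1cc([C@H](O)[C@H](CO)c2cc(CCCO[Si](c3ccccc3)(c3ccccc3)C(C)(C)C)cc(OC)c2OCc2ccccc2)ccc1O[Si](C(C)C)(C(C)C)C(C)C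
F8 | step 8 | (1R,2S)-2-{2-(benzyloxy)-5-[3-(tert-butyldiphenylsilyloxy)propyl]-3-methoxyphenyl}-3-(tert-butyldimethylsilyloxy)-1-(3-methoxy-4-triisopropylsilyloxyphenyl)propan-1-ol | COc1cc([C@H](O)[C@H](CO[Si](C)(C)C(C)(C)C)c2cc(CCCO[Si](c3ccccc3)(c3ccccc3)C(C)(C)C)cc(OC)c2OCc2ccccc2)ccc1O[Si](C(C)C)(C(C)C)C(C)C
F9 | step 8 | (1R,2S)-3-(tert-butyldimethylsilyloxy)-2-{5-[3-(tert-butyldiphenylsilyloxy)propyl]-2-hydroxy-3-methoxyphenyl}-1-(3-methoxy-4-triisopropylsilyloxyphenyl)propan-1-ol | COc1cc([C@H](O)[C@H](CO[Si](C)(C)C(C)(C)C)c2cc(CCCO[Si](c3ccccc3)(c3ccccc3)C(C)(C)C)cc(OC)c2O)ccc1O[Si](C(C)C)(C(C)C)C(C)C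
F10 | step 5 | (S)-3-(tert-butyldimethylsilyloxy)-2-{5-[3-(tert-butyldiphenylsilyloxy)propyl]-2-fluorophenyl}-1-(3-methoxy-4-triisopropylsilyloxyphenyl)propan-1-one | COc1cc(C(=O)[C@H](CO[Si](C)(C)C(C)(C)C)c2cc(CCCO[Si](c3ccccc3)(c3ccccc3)C(C)(C)C)ccc2F)ccc1O[Si](C(C)C)(C(C)C)C(C)C
F11 | step 2 | methyl 2-(5-bromo-2-fluorophenyl)acetate | COC(=O)Cc1cc(Br)ccc1F
F12 | step 2 | methyl 2-[2-fluoro-5-(3-hydroxyprop-1-yn-1-yl)phenyl]acetate | COC(=O)Cc1cc(C#CCO)ccc1F
F13 | step 2 | methyl 2-[2-fluoro-5-(3-hydroxypropyl)phenyl]acetate | COC(=O)Cc1cc(CCCO)ccc1F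
F14 | step 2 | methyl 2-{5-[3-(tert-butyldiphenylsilyloxy)propyl]-2-fluorophenyl}acetate | COC(=O)Cc1cc(CCCO[Si](c2ccccc2)(c2ccccc2)C(C)(C)C)ccc1F
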